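## Analysis of the target

The target 34 is a labdane: a trans-fused decalin (ring A = C1–C5, C10; ring B = C5–C10) with an exocyclic C8=C17 methylene, a C9 side chain ending in an (E)-trisubstituted allylic alcohol (C13=C14, C15–OH), an axial carboxyl C19 on the quaternary C4, a benzoate on O6 and a free hydroxyl on C7. Its six contiguous stereocentres are (4S,5R,6S,7S,9S,10R): the C10 methyl (C20), the C19 carboxyl and the C6 benzoate share the β face in a 1,3-diaxial array, H5 is α (trans fusion), the C7 hydroxyl is α and trans-diaxial to the benzoate, and H9 is β, so the side chain is axial on the α face. This axial side chain is the less stable C9 epimer, so it cannot be reached by equilibration or by hydrogen delivery to the open α face. The sensitive groups are two allylic alcohols, an exocyclic alkene that can migrate into the ring, and the benzoate. A free 6β-hydroxyl next to an axial C19 carbonyl would close to the 19,6-lactol or lactone, so the benzoate has to be in place before C19 becomes an axial carbonyl. The hard points are the two quaternary carbons C4 and C10 flanking C5, the differentiated trans-diol at C6/C7, and a side-chain alkene that competes in any electrophilic oxidation of ring B. The strategy rests on ring B: the methyl-bearing carbons C8 and C10 flank C9, and C6, para to C9, carries oxygen. That is the pattern of 2,6-dimethyl-1,4-benzoquinone 4 with its carbonyls at C9 and C6, and ring A is the cyclohexene formed when a diene adds across C5=C10.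

## Retrosynthetic reasoning

34 ⇒ 31. The C7–O bond is cut first. An allylic alcohol beside an exocyclic methylene is the retron of a Schenck ene reaction of the C7=C8 alkene bearing the C17 methyl. C15 is taken back to the aldehyde, because an enal does not compete for the electrophilic oxygen whereas an allylic ether in the side chain would. Forward, oxygen must add to the α face of C7 and take hydrogen from C17; one reduction then gives both alcohols.

31 ⇒ 29 ⇒ 28. These are functional-group changes only. The enal comes from the PMB ether 29, and the C19 acid comes from the aldehyde 28 before the enal exists, so that the oxidant meets one aldehyde.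

28 ⇒ 26. The C4–C18 bond is cut. Methylation of the exocyclic enolate 27 builds the quaternary C4, and equatorial attack puts the formyl group axial as C19. It is done late because C19 has to stay a protected alcohol through the organolithium and hydrazone steps. It is done after benzoylation so that a free 6β-hydroxyl never meets the axial formyl group.

26 ⇒ 24. The silyl ether from the diene is removed and the alcohol 25 oxidised; no skeletal change.

24 ⇒ 21 ⇒ 20. The C9–H bond is the stereochemical crux. It is traced to the C7 carbonyl of enone 20: the tosylhydrazone 21 is reduced at C7 from the open α face, and the resulting β nitrogen hands its hydrogen to the β face of C9 as the alkene moves to C7=C8. This gains the contra-thermodynamic axial side chain by an intramolecular delivery.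

20 ⇒ 19 ⇒ 18. The C7 carbonyl is traced to the tertiary allylic alcohol 19 by an oxidative 1,3-transposition. This moves the oxygen that the quinone supplied at C9 to C7, where the target needs it. The benzoate is put on diol 18 while C4 still has hydrogen on the β face and O6 is accessible.

18 ⇒ 8 + 17. The C9–C11 bond is cut at the C9 carbonyl of 8. The side chain enters as the alkyllithium 17, made from iodide 16.

16 ⇒ 13 ⇒ 10 ⇒ 9. The C13–C16 and C14–C15 bonds are cut together. Syn carbometalation of the alkyne 10 and hydroxymethylation fix the E alkene in 13 with no olefination step.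

8 ⇒ 7 ⇒ 6. The C2=C3 alkene left by the cycloaddition is saturated, and the C6 alcohol comes from the less hindered carbonyl of ene-dione 6, reduced anti to the C10 methyl.

6 ⇒ 5. C5 is inverted by enolisation toward the C6 carbonyl. The cis adduct 5 is what the cycloaddition gives; the trans fusion of the target is reached by equilibration.

5 ⇒ 3 + 4. The C1–C10 and C4–C5 bonds are cut. One cycloaddition of diene 3 across a methylated alkene of quinone 4 makes ring A, the quaternary C10, C5 and the C4 carbon with its one-carbon substituent, and leaves the two carbonyls that become O6 and O7. No other cut delivers as much from two simple compounds.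

3 ⇒ 2 ⇒ 1. The diene is the silyl ether of the alcohol 2, obtained by reducing acid 1.

## Alternatives that were turned down

Alternative 1: Ring B is made first as a cyclohexanone, with the C9–C11 and C10–C20 bonds cut; ring A is annulated later from the C5 carbonyl and a three-carbon arm. In the forward key step the side-chain cuprate adds to enone A1 anti to the silyloxy group and the enolate is methylated at C10, giving A2. In its favour, the route is convergent and the full side chain, its axial orientation and its trans relation to the C10 methyl come from one operation. On that point it is stronger than the chosen route, which needs steps 12 and 14–16 to place and orient the chain. Against it, the enolate is tetrasubstituted and must be C-methylated to a quaternary centre beside the new branch, where proton transfer and slow trapping compete. A2 still lacks ring A, the quaternary C4, the C5 configuration and any oxygen at C6 or C7, and A1 needs its own enantioselective synthesis. The chosen route instead has ring A, C10, C5, the C4 carbon and the C6 oxygen in place after four steps.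

Alternative 2: Both rings are cut at C4–C5 and C9–C10 from an open-chain β-keto ester with a chiral ester group (one enantiomer, whichever gives the decalin configuration of A3). Forward, Mn(OAc)3 makes the C4 radical, which adds to C5=C10; the C10 radical adds to the Z-configured C8=C9 alkene; Cu(OAc)2 oxidises the C8 radical with loss of a C17 hydrogen, giving A3. In its favour, two rings, both quaternary carbons, C19 at the acid level and the exocyclic alkene arise in one step, and the Z geometry translates into 9β-H. In ring-building economy it is stronger than the chosen route. Against it, A3 has CH2 groups at C6 and C7 and an unwanted C3 carbonyl. C7 could be oxidised allylically, but C6 is unactivated, so the trans-diaxial 6,7-diol monoester would need a long detour. The bulky ester must be cleaved from the hindered axial C19, the side chain stops at C12, and control of a Z-olefin transition state by a remote auxiliary is less secure than for all-E polyenes. The chosen route takes both ring-B oxygens from the quinone carbonyls and needs no oxidation of an unactivated position.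

Alternative 3: Ring B is cut at C7–C8, starting from a fully substituted ring A that carries an acetyl group on C5 and a vinyl-bearing branch on C10. Forward, the C6 silyl enol ether attacks the alkene activated by Pd(OAc)2, C7–C8 forms, and β-hydride loss gives the exocyclic alkene in A4. In its favour, A4 already has the C6 carbonyl, the 8(17)-alkene, the whole side chain with C9 set and the C19 ester. Its end game (C7 hydroxylation, C6 reduction, benzoylation) is more direct than that of the chosen route. Against it, the cyclisation substrate needs C4, C5, C10 and the exocyclic C9 centre assembled beforehand on a monocyclic ring, a long linear sequence with weak control at C9. Divalent palladium is usually consumed in stoichiometric amount. The β,γ-unsaturated ketone A4 tends to move its alkene into conjugation. The hindered methyl ester cannot be hydrolysed beside a benzoate, and reducing C6 next to the C19 ester invites lactonisation. The chosen route offers a catalytic three-stereocentre entry to the bicycle from two simple compounds, with all later centres set on a rigid decalin.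

Key step: step 3

Convention: bicyclic compounds use labdane numbering (C17 on C8, C20 on C10, side chain C11–C16); the C4 substituent that becomes the carboxyl is C19 and the methyl added to C4 is C18; β is the face of the C10 methyl.

Assumption: the (R)-configured catalyst is taken as the antipode that leaves open the quinone face leading to 5; if the sense is the opposite, the (S)-catalyst is used and nothing else changes.

## Route

Step 1
Reactants: 1 (E)-penta-2,4-dienoic acid
Product: 2 (E)-penta-2,4-dien-1-ol
Conditions: LiAlH4, Et2O, 0 °C → rt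
Reagents that add atoms: none
Why: LiAlH4 reduction of a carboxylic acid to the primary alcohol; the carboxylate is reduced without touching the conjugated diene and the E geometry is kept.

Step 2
Reactants: 2 (E)-penta-2,4-dien-1-ol
Product: 3 (E)-tert-butyldimethyl(penta-2,4-dienyloxy)silane
Conditions: TBSCl, imidazole, CH2Cl2, 0 °C → rt
Reagents that add atoms: tert-butyldimethylsilyl chloride, CC(C)(C)[Si](C)(C)Cl
Why: Silylation of a primary alcohol; the TBS ether should tolerate the Lewis acid of step 3 and every step up to its removal in step 17.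

Step 3
Reactants: 3 (E)-tert-butyldimethyl(penta-2,4-dienyloxy)silane; 4 2,6-dimethyl-1,4-benzoquinone
Product: 5 cis-fused ene-dione adduct (10β-CH3; 5β-H; 4β-H; 4α-CH2OTBS)
Conditions: triflimide salt of the N-protonated (R)-oxazaborolidine from α,α-diphenylprolinol and o-tolylboronic acid, [C24H25BNO][N(SO2CF3)2] (20 mol%), CH2Cl2, −78 → −40 °C
Reagents that add atoms: none
Why: The cationic boron binds the C6 carbonyl of 4, the only one flanked by C–H groups, and lowers the LUMO of the C5=C10 bond. A concerted but asynchronous endo [4+2] cycloaddition follows (catalysed quinone Diels–Alder reaction; closest known class: oxazaborolidinium-catalysed additions of 1-substituted dienes to alkylbenzoquinones): the free terminus of 3 bonds first to C10, the β carbon of the activated enone, forming C1–C10, and the substituted terminus closes C4–C5. Ring A closes as a six-membered carbocycle by suprafacial cycloaddition on both partners. C10 is set by the catalyst, which shields one face of the bound quinone. C5 follows from suprafacial addition, so H5 is cis to C20. C4 follows from the endo transition state and the E diene, which put H4 cis to H5 and the silyloxymethyl group on the opposite face. The step needs regiocontrol (secured by coordination at the unhindered C6 carbonyl, so that the larger HOMO coefficient at the free diene terminus meets C10) and enantioface control (catalyst); there is no site problem because the two methylated alkenes of 4 are equivalent by symmetry. The quaternary C10 blocks aromatisation of the adduct.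

Step 4
Reactants: 5 cis-fused ene-dione adduct
Product: 6 trans-fused ene-dione (5α-H)
Conditions: 1,8-diazabicyclo[5.4.0]undec-7-ene (0.2 equiv), CH2Cl2, rt
Reagents that add atoms: none
Why: Base-mediated epimerisation through the C5 enolate (thermodynamic equilibration); C5 is the only enolisable ring-fusion position because C10 is quaternary, and the trans-fused decalin should be the more stable epimer.

Step 5
Reactants: 6 trans-fused ene-dione
Product: 7 6β-hydroxy-2,7-dien-9-one
Conditions: NaBH4 (1.0 equiv), CeCl3·7H2O, MeOH/CH2Cl2, −78 °C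
Reagents that add atoms: none
Why: Luche 1,2-reduction; C6 lies between CH groups whereas C9 lies between the quaternary C10 and the methylated C8, so one equivalent of hydride should take C6 only. Hydride enters from the α face because the axial C10 methyl covers the β face, giving the 6β alcohol.

Step 6
Reactants: 7 6β-hydroxy-2,7-dien-9-one
Product: 8 6β-hydroxy-7-en-9-one with saturated ring A
Conditions: H2 (1 atm), RhCl(PPh3)3 (5 mol%), benzene, rt
Reagents that add atoms: none
Why: Homogeneous hydrogenation; RhCl(PPh3)3 reduces the unhindered cis-disubstituted C2=C3 bond and should leave the trisubstituted conjugated C7=C8 bond. No stereocentre is formed.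

Step 7
Reactants: 9 but-3-yn-1-ol
Product: 10 (but-3-ynyloxy)(tert-butyl)dimethylsilane
Conditions: TBSCl, imidazole, DMF, rt
Reagents that add atoms: tert-butyldimethylsilyl chloride, CC(C)(C)[Si](C)(C)Cl
Why: Silylation of the primary alcohol; the silyl ether is compatible with the organoaluminium chemistry of step 8.

Step 8
Reactants: 10 (but-3-ynyloxy)(tert-butyl)dimethylsilane
Product: 13 (E)-5-(tert-butyldimethylsilyloxy)-3-methylpent-2-en-1-ol, via alkenyldimethylalane 11 (not isolated), via lithium alkenylalanate 12 (not isolated)
Conditions: AlMe3 (2.5 equiv), Cp2ZrCl2 (0.25 equiv), CH2Cl2, 0 °C → rt; then n-BuLi, THF/hexane, −78 °C; (CH2O)n, −78 °C → rt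
Reagents that add atoms: trimethylaluminium, C[Al](C)C; formaldehyde (as paraformaldehyde), C=O
Why: Negishi carboalumination: syn addition of methyl and aluminium puts methyl on the internal carbon, so the trisubstituted alkene is E by construction. The alanate is hydroxymethylated with retention of geometry.

Step 9
Reactants: 13 (E)-5-(tert-butyldimethylsilyloxy)-3-methylpent-2-en-1-ol
Product: 14 tert-butyl{[(E)-5-(4-methoxybenzyloxy)-3-methylpent-3-enyl]oxy}dimethylsilane
Conditions: NaH, 4-methoxybenzyl chloride, Bu4NI (cat.), THF/DMF, 0 °C → rt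
Reagents that add atoms: 4-methoxybenzyl chloride, COc1ccc(CCl)cc1
Why: Williamson ether synthesis on the allylic alkoxide; the PMB ether survives organolithium, chromium and borane reagents and is removed oxidatively in step 21.

Step 10
Reactants: 14 tert-butyl{[(E)-5-(4-methoxybenzyloxy)-3-methylpent-3-enyl]oxy}dimethylsilane
Product: 15 (E)-5-(4-methoxybenzyloxy)-3-methylpent-3-en-1-ol
Conditions: tetrabutylammonium fluoride, THF, rt
Reagents that add atoms: none
Why: Fluoride-mediated desilylation; the PMB ether and the alkene are inert.

Step 11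
Reactants: 15 (E)-5-(4-methoxybenzyloxy)-3-methylpent-3-en-1-ol
Product: 16 1-{[(E)-5-iodo-3-methylpent-2-enyl]oxymethyl}-4-methoxybenzene
Conditions: I2, PPh3, imidazole, CH2Cl2, 0 °C
Reagents that add atoms: iodine, II
Why: Appel-type iodination; SN2 displacement at the primary carbinol under neutral conditions that spare the allylic ether and the E alkene.

Step 12
Reactants: 16 1-{[(E)-5-iodo-3-methylpent-2-enyl]oxymethyl}-4-methoxybenzene; 8 6β-hydroxy-7-en-9-one with saturated ring A
Product: 18 6β,9-dihydroxy-7-ene carrying the side chain on C9, via alkyllithium 17 (not isolated)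
Conditions: 16, t-BuLi (2.1 equiv), Et2O, −78 °C; then 8 (0.35 equiv), THF, −78 → −40 °C; aq. NH4Cl
Reagents that add atoms: none
Why: Iodine–lithium exchange, then 1,2-addition of the alkyllithium to a hindered, non-enolisable enone; the first equivalent of 17 deprotonates the C6 hydroxyl, hence the excess. Attack from the α face, away from the C10 methyl, is expected, but the C9 carbinol configuration is erased in step 14.

Step 13
Reactants: 18 6β,9-dihydroxy-7-ene carrying the side chain on C9
Product: 19 6β-benzoate of the tertiary allylic alcohol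
Conditions: BzCl, pyridine, 4-(dimethylamino)pyridine (cat.), CH2Cl2, 0 °C → rt
Reagents that add atoms: benzoyl chloride, O=C(Cl)c1ccccc1
Why: DMAP-catalysed acylation; the secondary 6β-hydroxyl reacts and the tertiary C9 hydroxyl does not. C4 still carries hydrogen on the β face here, so O6 is more accessible than it would be once C19 is axial.

Step 14
Reactants: 19 6β-benzoate of the tertiary allylic alcohol
Product: 20 6β-benzoyloxy-8-en-7-one
Conditions: pyridinium chlorochromate [C5H5NH][CrO3Cl], 4 Å molecular sieves, CH2Cl2, rt
Reagents that add atoms: none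
Why: Babler–Dauben oxidative 1,3-transposition: the chromate ester of the tertiary allylic alcohol shifts to C7 and is oxidised there, moving the oxygen from C9 to C7 and the alkene to C8=C9. The 6α-hydrogen lies near the plane of the new carbonyl, which should retard enolisation and protect the C6 configuration.

Step 15
Reactants: 20 6β-benzoyloxy-8-en-7-one
Product: 21 C7 tosylhydrazone of 20
Conditions: TsNHNH2, pyridinium p-toluenesulfonate (cat.), EtOH, 60 °C
Reagents that add atoms: p-toluenesulfonyl hydrazide, Cc1ccc(S(=O)(=O)NN)cc1
Why: Hydrazone condensation at the only carbonyl that can condense; mild acid catalysis is chosen to spare the α-benzoyloxy centre.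

Step 16
Reactants: 21 C7 tosylhydrazone of 20
Product: 24 6β-benzoyloxy-9β-H-7,13E-diene (side chain α), via allylic tosylhydrazine 22 (not isolated), via allylic diazene 23 (not isolated)
Conditions: catecholborane (3 equiv), CHCl3, 0 °C → rt; then NaOAc·3H2O, reflux
Reagents that add atoms: none
Why: Reduction of an α,β-unsaturated tosylhydrazone with 1,3-transposition (hydride addition, sulfinate loss, retro-ene of the allylic diazene). Hydride should add to C7 from the α face, opposite the pseudoaxial 6β-benzoate and the C10 methyl, so the diazene nitrogen stands on the β face and passes its hydrogen suprafacially to the β face of C9. This sets 9β-H with the side chain axial and returns the alkene to C7=C8.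

Step 17
Reactants: 24 6β-benzoyloxy-9β-H-7,13E-diene
Product: 25 C19 primary alcohol
Conditions: HF·pyridine, pyridine, THF, 0 °C → rt
Reagents that add atoms: none
Why: Buffered fluoride desilylation of the primary TBS ether; the slightly acidic medium should prevent benzoyl migration and leave the PMB ether.

Step 18
Reactants: 25 C19 primary alcohol
Product: 26 C19 aldehyde (4α-CHO; 4β-H)
Conditions: Dess–Martin periodinane, NaHCO3, CH2Cl2, rt
Reagents that add atoms: none
Why: Dess–Martin oxidation of the only free hydroxyl; the C4 configuration is of no consequence because it is planarised in step 19.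

Step 19
Reactants: 26 C19 aldehyde
Product: 28 4β-formyl-4α-methyl compound, via potassium enolate 27 (not isolated)
Conditions: KOt-Bu (1.3 equiv), MeI (10 equiv), THF, −40 → 0 °C
Reagents that add atoms: iodomethane, CI
Why: Enolate C-alkylation of an α-branched aldehyde: the exocyclic enolate is methylated from the α (equatorial) face because the axial C10 methyl and the 6β-benzoate cover the β face. The methyl ends at 4α and the formyl group axial at 4β as C19. MeI is present before the base, so the enolate is trapped as it forms and the benzoate meets little alkoxide.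

Step 20
Reactants: 28 4β-formyl-4α-methyl compound
Product: 29 19-oic acid
Conditions: NaClO2, NaH2PO4, 2-methyl-2-butene, t-BuOH/H2O, rt
Reagents that add atoms: sodium chlorite, [Na+].[O-]Cl=O
Why: Pinnick oxidation, which works on hindered aldehydes; the scavenger removes hypochlorite before it can reach the two trisubstituted alkenes or the PMB ring.

Step 21
Reactants: 29 19-oic acid
Product: 31 15-oxo acid (13E enal), via allylic alcohol 30 (not isolated)
Conditions: DDQ (1.3 equiv), CH2Cl2/pH 7 buffer, 0 °C → rt; then Dess–Martin periodinane, NaHCO3, CH2Cl2, rt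
Reagents that add atoms: none
Why: Oxidative PMB ether cleavage by DDQ, then Dess–Martin oxidation of the released allylic alcohol. The enal makes the side-chain alkene electron-poor for step 22, and the neutral conditions should keep its E geometry.

Step 22
Reactants: 31 15-oxo acid (13E enal)
Product: 34 6β-benzoyloxy-7α,15-dihydroxy-9β-H-labda-8(17),13E-dien-19-oic acid, via hydroperoxy enal 32 (not isolated), via hydroxy enal 33 (not isolated)
Conditions: O2, visible light, 5,10,15,20-tetraphenylporphyrin (cat.), CH2Cl2, 0 °C; then PPh3; then MeOH, CeCl3·7H2O, NaBH4, −20 °C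
Reagents that add atoms: oxygen, O=O
Why: Schenck ene reaction, then reduction: singlet oxygen should add to C7 of the only electron-rich alkene from the α face, since the 6β-benzoate and the C10 methyl close the β face, and take hydrogen from C17, the only allylic hydrogen within reach on that face. This gives the 7α-hydroperoxide and the exocyclic alkene. PPh3 reduces the O–O bond with retention, and the Luche reduction converts the enal into the allylic alcohol without touching benzoate or acid.

## Compound list

1 | (E)-penta-2,4-dienoic acid | C=C/C=C/C(=O)O | starting material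
2 | (E)-penta-2,4-dien-1-ol | C=C/C=C/CO | intermediate
3 | (E)-tert-butyldimethyl(penta-2,4-dienyloxy)silane | C=C/C=C/CO[Si](C)(C)C(C)(C)C | intermediate
4 | 2,6-dimethyl-1,4-benzoquinone | CC1=CC(=O)C=C(C)C1=O | starting material
5 | cis-fused adduct, 5-[(tert-butyldimethylsilyloxy)methyl]-2,8a-dimethyl-4a,5,8,8a-tetrahydronaphthalene-1,4-dione; labdane numbering: 2,7-diene-6,9-dione, 10β-CH3, 5β-H, 4β-H, 4α-CH2OTBS | CC=1C(=O)[C@@]2(C)CC=C[C@@H](CO[Si](C)(C)C(C)(C)C)[C@H]2C(=O)C=1 | intermediate
6 | trans-fused C5 epimer of 5 (5α-H, 10β-CH3, 4β-H, 4α-CH2OTBS) | CC=1C(=O)[C@@]2(C)CC=C[C@@H](CO[Si](C)(C)C(C)(C)C)[C@@H]2C(=O)C=1 | intermediate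
7 | 6β-hydroxy-2,7-dien-9-one (5α-H, 10β-CH3, 4α-CH2OTBS, 8-CH3) | CC=1C(=O)[C@@]2(C)CC=C[C@@H](CO[Si](C)(C)C(C)(C)C)[C@@H]2[C@H](O)C=1 | intermediate
8 | 6β-hydroxy-7-en-9-one with saturated ring A (5α-H, 10β-CH3, 4α-CH2OTBS) | CC=1C(=O)[C@@]2(C)CCC[C@@H](CO[Si](C)(C)C(C)(C)C)[C@@H]2[C@H](O)C=1 | intermediate
9 | but-3-yn-1-ol | C#CCCO | starting material
10 | (but-3-ynyloxy)(tert-butyl)dimethylsilane | C#CCCO[Si](C)(C)C(C)(C)C | intermediate
11 | [(E)-4-(tert-butyldimethylsilyloxy)-2-methylbut-1-enyl]dimethylalane | CC(C)(C)[Si](C)(C)OCC/C(C)=C/[Al](C)C | intermediate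
12 | lithium butyl[(E)-4-(tert-butyldimethylsilyloxy)-2-methylbut-1-enyl]dimethylaluminate | CC(C)(C)[Si](C)(C)OCC/C(C)=C/[Al-](C)(C)CCCC.[Li+] | intermediate
13 | (E)-5-(tert-butyldimethylsilyloxy)-3-methylpent-2-en-1-ol | CC(C)(C)[Si](C)(C)OCC/C(C)=C/CO | intermediate
14 | tert-butyl{[(E)-5-(4-methoxybenzyloxy)-3-methylpent-3-enyl]oxy}dimethylsilane | CC(C)(C)[Si](C)(C)OCC/C(C)=C/COCc1ccc(OC)cc1 | intermediate
15 | (E)-5-(4-methoxybenzyloxy)-3-methylpent-3-en-1-ol | OCC/C(C)=C/COCc1ccc(OC)cc1 | intermediate
16 | 1-{[(E)-5-iodo-3-methylpent-2-enyl]oxymethyl}-4-methoxybenzene | ICC/C(C)=C/COCc1ccc(OC)cc1 | intermediate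
17 | [(E)-5-(4-methoxybenzyloxy)-3-methylpent-3-enyl]lithium | [Li]CC/C(C)=C/COCc1ccc(OC)cc1 | intermediate
18 | 6β,9β-dihydroxy-7-ene with the PMB-protected side chain 9α (5α-H, 10β-CH3, 4α-CH2OTBS; C9 as expected for α attack, not relevant later) | CC=1[C@@](O)(CC/C(C)=C/COCc3ccc(OC)cc3)[C@@]2(C)CCC[C@@H](CO[Si](C)(C)C(C)(C)C)[C@@H]2[C@H](O)C=1 | intermediate
19 | 6β-benzoate of 18 (9-hydroxyl free) | CC=1[C@@](O)(CC/C(C)=C/COCc3ccc(OC)cc3)[C@@]2(C)CCC[C@@H](CO[Si](C)(C)C(C)(C)C)[C@@H]2[C@H](OC(=O)c3ccccc3)C=1 | intermediate
20 | 6β-benzoyloxy-8-en-7-one with the side chain on C9 (5α-H, 10β-CH3, 4α-CH2OTBS) | CC1=C(CC/C(C)=C/COCc3ccc(OC)cc3)[C@@]2(C)CCC[C@@H](CO[Si](C)(C)C(C)(C)C)[C@@H]2[C@H](OC(=O)c3ccccc3)C1=O | intermediate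
21 | C7 p-toluenesulfonylhydrazone of 20 | CC1=C(CC/C(C)=C/COCc3ccc(OC)cc3)[C@@]2(C)CCC[C@@H](CO[Si](C)(C)C(C)(C)C)[C@@H]2[C@H](OC(=O)c3ccccc3)C1=NNS(=O)(=O)c1ccc(C)cc1 | intermediate
22 | 7β-(2-tosylhydrazinyl)-7α-H-8-ene (N-borylated in the flask) | CC1=C(CC/C(C)=C/COCc3ccc(OC)cc3)[C@@]2(C)CCC[C@@H](CO[Si](C)(C)C(C)(C)C)[C@@H]2[C@H](OC(=O)c3ccccc3)[C@@H]1NNS(=O)(=O)c1ccc(C)cc1 | intermediate
23 | 7β-diazenyl-8-ene (allylic diazene) | CC1=C(CC/C(C)=C/COCc3ccc(OC)cc3)[C@@]2(C)CCC[C@@H](CO[Si](C)(C)C(C)(C)C)[C@@H]2[C@H](OC(=O)c3ccccc3)[C@@H]1N=N | intermediate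
24 | 6β-benzoyloxy-15-(4-methoxybenzyloxy)-19-(tert-butyldimethylsilyloxy)-9β-H-7,13E-diene (side chain 9α, 4β-H, 5α-H, 10β-CH3) | CC=1[C@@H](CC/C(C)=C/COCc3ccc(OC)cc3)[C@@]2(C)CCC[C@@H](CO[Si](C)(C)C(C)(C)C)[C@@H]2[C@H](OC(=O)c3ccccc3)C=1 | intermediate
25 | C19 alcohol from 24 (4α-CH2OH, 4β-H) | CC=1[C@@H](CC/C(C)=C/COCc3ccc(OC)cc3)[C@@]2(C)CCC[C@@H](CO)[C@@H]2[C@H](OC(=O)c3ccccc3)C=1 | intermediate
26 | C19 aldehyde (4α-CHO, 4β-H) | CC=1[C@@H](CC/C(C)=C/COCc3ccc(OC)cc3)[C@@]2(C)CCC[C@@H](C=O)[C@@H]2[C@H](OC(=O)c3ccccc3)C=1 | intermediate
27 | potassium C4=C19 enolate of 26 | CC=1[C@@H](CC/C(C)=C/COCc3ccc(OC)cc3)[C@@]2(C)CCCC(=C[O-])[C@@H]2[C@H](OC(=O)c3ccccc3)C=1.[K+] | intermediate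
28 | 6β-benzoyloxy-15-(4-methoxybenzyloxy)-9β-H-labda-7,13E-dien-19-al (4β-CHO, 4α-CH3) | CC=1[C@@H](CC/C(C)=C/COCc3ccc(OC)cc3)[C@@]2(C)CCC[C@](C)(C=O)[C@@H]2[C@H](OC(=O)c3ccccc3)C=1 | intermediate
29 | 6β-benzoyloxy-15-(4-methoxybenzyloxy)-9β-H-labda-7,13E-dien-19-oic acid | CC=1[C@@H](CC/C(C)=C/COCc3ccc(OC)cc3)[C@@]2(C)CCC[C@](C)(C(=O)O)[C@@H]2[C@H](OC(=O)c3ccccc3)C=1 | intermediate
30 | 6β-benzoyloxy-15-hydroxy-9β-H-labda-7,13E-dien-19-oic acid | CC=1[C@@H](CC/C(C)=C/CO)[C@@]2(C)CCC[C@](C)(C(=O)O)[C@@H]2[C@H](OC(=O)c3ccccc3)C=1 | intermediate
31 | 6β-benzoyloxy-15-oxo-9β-H-labda-7,13E-dien-19-oic acid | CC=1[C@@H](CC/C(C)=C/C=O)[C@@]2(C)CCC[C@](C)(C(=O)O)[C@@H]2[C@H](OC(=O)c3ccccc3)C=1 | intermediate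
32 | 6β-benzoyloxy-7α-hydroperoxy-15-oxo-9β-H-labda-8(17),13E-dien-19-oic acid | C=C1[C@@H](CC/C(C)=C/C=O)[C@@]2(C)CCC[C@](C)(C(=O)O)[C@@H]2[C@H](OC(=O)c2ccccc2)[C@H]1OO | intermediate
33 | 6β-benzoyloxy-7α-hydroxy-15-oxo-9β-H-labda-8(17),13E-dien-19-oic acid | C=C1[C@@H](CC/C(C)=C/C=O)[C@@]2(C)CCC[C@](C)(C(=O)O)[C@@H]2[C@H](OC(=O)c2ccccc2)[C@H]1O | intermediate
34 | (4S,5R,6S,7S,9S,10R)-6β-benzoyloxy-7α,15-dihydroxy-9β-H-labda-8(17),13E-dien-19-oic acid (CNP0149011.1) | C=C1[C@@H](CC/C(C)=C/CO)[C@@]2(C)CCC[C@](C)(C(=O)O)[C@@H]2[C@H](OC(=O)c2ccccc2)[C@H]1O | target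

## Step count and least certain steps

Total: 22 steps. Longest linear sequence: 17 steps (steps 1–6 and 12–22, from 1); the side-chain branch (steps 7–11) joins at step 12.

Step 3 (key step). The trisubstituted alkene of 4 may react too slowly with a diene activated only by an alkyl group. The uncatalysed background reaction, coordination at the hindered carbonyl, or catalyst decay would then erode facial and regiochemical control. Fallback: from 3 and 4, cycloaddition promoted by BF3·OEt2 gives 5 together with its mirror-image adduct F1. Epimerisation as in step 4 gives 6 with its enantiomer F2, and Luche reduction as in step 5 gives 7 with its enantiomer F3. Steglich esterification with (S)-2-methoxy-2-phenylacetic acid (N,N'-dicyclohexylcarbodiimide, 4-(dimethylamino)pyridine) gives the diastereomeric esters, the (S)-methoxyphenylacetate of 7 F4 and the (S)-methoxyphenylacetate of the enantiomer F5, which are separated. Methanolysis of F4 (K2CO3, MeOH) returns to the route at 7.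

Step 4. Equilibration may stop short of the trans epimer: in 6 the equatorial C4 substituent lies close to the C6 carbonyl oxygen, which costs part of the usual trans preference. Fallback by kinetic rather than thermodynamic control: from 5, LiN(SiMe3)2 in THF at −78 °C gives the lithium dienolate F6. Quenching with acetic acid at −78 °C should protonate C5 from the α face, anti to the axial C10 methyl, returning at 6.

Step 16 (with step 15). Condensation at the hindered C7 carbonyl may be slow enough to allow enolisation toward C6. Hydride may also add to the C=N bond from the β face, which would put the hydrogen on the α face of C9. Fallback with nitrogen introduced by substitution: from 20, Luche reduction gives the 7β-allylic alcohol F7, and methyl chloroformate with pyridine gives the 7β-methyl carbonate F8. Tsuji–Trost allylation of N-isopropylidene-N'-(2-nitrobenzenesulfonyl)hydrazine with Pd(PPh3)4 (zerovalent palladium) proceeds with net retention and gives the 7β-N-allyl sulfonyl hydrazone F9. Acetic acid in trifluoroethanol/water releases the diazene 23, which rearranges to 24. Benzoyl migration between the cis oxygens at C6 and C7 of F7 has to be watched.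

Step 19. tert-Butoxide or the enolate oxygen may attack the neighbouring benzoate (acyl transfer), and some O-methylation can occur. Fallback without a free enolate: from 26, TBSOTf and Et3N give the silyl enol ether F10. Simmons–Smith cyclopropanation (Et2Zn, CH2I2) from the open α face gives the siloxycyclopropane F11. Acid-mediated ring opening (TsOH, MeOH/CH2Cl2) breaks the bond between the oxygenated carbon and the new CH2, returning at 28.

Step 22. The ene reaction may be slow at an alkene that is hindered and deactivated by the allylic benzoate. Attack on the β face, rearrangement of the allylic hydroperoxide, or photo-oxidation of the enal could then compete. Fallback by epoxidation and isomerisation: from 31, 3-chloroperoxybenzoic acid with NaHCO3 gives the 7α,8α-epoxide F12; the enal alkene is inert to peracid. TMSOTf and 2,6-lutidine followed by 1,8-diazabicyclo[5.4.0]undec-7-ene open it to the 7α-trimethylsilyl ether F13 with the exocyclic alkene. Aqueous citric acid removes the silyl group and returns at 33, which is reduced as in the last stage of step 22.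

## Further compounds

F1 | step 3 | enantiomer of cis adduct 5 | CC=1C(=O)[C@]2(C)CC=C[C@H](CO[Si](C)(C)C(C)(C)C)[C@@H]2C(=O)C=1
F2 | step 3 | enantiomer of trans ene-dione 6 | CC=1C(=O)[C@]2(C)CC=C[C@H](CO[Si](C)(C)C(C)(C)C)[C@H]2C(=O)C=1
F3 | step 3 | enantiomer of alcohol 7 | CC=1C(=O)[C@]2(C)CC=C[C@H](CO[Si](C)(C)C(C)(C)C)[C@H]2[C@@H](O)C=1
F4 | step 3 | (S)-2-methoxy-2-phenylacetate of 7 | CC=1C(=O)[C@@]2(C)CC=C[C@@H](CO[Si](C)(C)C(C)(C)C)[C@@H]2[C@H](OC(=O)[C@@H](OC)c3ccccc3)C=1
F5 | step 3 | (S)-2-methoxy-2-phenylacetate of F3 | CC=1C(=O)[C@]2(C)CC=C[C@H](CO[Si](C)(C)C(C)(C)C)[C@H]2[C@@H](OC(=O)[C@@H](OC)c3ccccc3)C=1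
F6 | step 4 | lithium C5=C6 dienolate of 5 | CC=1C(=O)[C@@]2(C)CC=C[C@@H](CO[Si](C)(C)C(C)(C)C)C2=C([O-])C=1.[Li+]
F7 | step 16 | 6β-benzoyloxy-7β-hydroxy-8-ene | CC1=C(CC/C(C)=C/COCc3ccc(OC)cc3)[C@@]2(C)CCC[C@@H](CO[Si](C)(C)C(C)(C)C)[C@@H]2[C@H](OC(=O)c3ccccc3)[C@@H]1O
F8 | step 16 | 7β-methyl carbonate of F7 | CC1=C(CC/C(C)=C/COCc3ccc(OC)cc3)[C@@]2(C)CCC[C@@H](CO[Si](C)(C)C(C)(C)C)[C@@H]2[C@H](OC(=O)c3ccccc3)[C@@H]1OC(=O)OC
F9 | step 16 | 7β-[N-(2-nitrobenzenesulfonyl)-N'-isopropylidenehydrazinyl]-8-ene | CC1=C(CC/C(C)=C/COCc3ccc(OC)cc3)[C@@]2(C)CCC[C@@H](CO[Si](C)(C)C(C)(C)C)[C@@H]2[C@H](OC(=O)c3ccccc3)[C@@H]1N(N=C(C)C)S(=O)(=O)c1ccccc1[N+](=O)[O-]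
F10 | step 19 | C4=C19 tert-butyldimethylsilyl enol ether of 26 | CC=1[C@@H](CC/C(C)=C/COCc3ccc(OC)cc3)[C@@]2(C)CCCC(=CO[Si](C)(C)C(C)(C)C)[C@@H]2[C@H](OC(=O)c3ccccc3)C=1
F11 | step 19 | spiro siloxycyclopropane at C4 (new CH2 on the α face) | CC=1[C@@H](CC/C(C)=C/COCc3ccc(OC)cc3)[C@@]2(C)CCC[C@@]3(CC3O[Si](C)(C)C(C)(C)C)[C@@H]2[C@H](OC(=O)c3ccccc3)C=1
F12 | step 22 | 7α,8α-epoxide of 31 | C[C@]12[C@@H](CC/C(C)=C/C=O)[C@@]3(C)CCC[C@](C)(C(=O)O)[C@@H]3[C@H](OC(=O)c3ccccc3)[C@H]1O2
F13 | step 22 | 7α-trimethylsilyl ether of 33 | C=C1[C@@H](CC/C(C)=C/C=O)[C@@]2(C)CCC[C@](C)(C(=O)O)[C@@H]2[C@H](OC(=O)c2ccccc2)[C@H]1O[Si](C)(C)C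
A1 | alternative 1 | 4-(tert-butyldimethylsilyloxy)-2-[3-(4-methoxybenzyloxy)propyl]cyclohex-2-en-1-one, single enantiomer | CC(C)(C)[Si](C)(C)O[C@@H]1C=C(CCCOCc2ccc(OC)cc2)C(=O)CC1
A2 | alternative 1 | 4-(tert-butyldimethylsilyloxy)-2-methyl-2-[3-(4-methoxybenzyloxy)propyl]-3-[(E)-3-methyl-5-(triisopropylsilyloxy)pent-3-enyl]cyclohexanone | CC(C)(C)[Si](C)(C)O[C@@H]1[C@@H](CC/C(C)=C/CO[Si](C(C)C)(C(C)C)C(C)C)[C@@](C)(CCCOCc2ccc(OC)cc2)C(=O)CC1
A3 | alternative 2 | 8-phenylmenthyl 3-oxo-12-(tert-butyldimethylsilyloxy)-13,14,15,16-tetranor-9β-H-labd-8(17)-en-19-oate (the SMILES omits the stereocentres of the auxiliary) | C=C1[C@@H](CCO[Si](C)(C)C(C)(C)C)[C@@]2(C)CCC(=O)[C@](C)(C(=O)OC3CC(C)CCC3C(C)(C)c3ccccc3)[C@@H]2CC1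
A4 | alternative 3 | methyl 6-oxo-15-(triisopropylsilyloxy)-9β-H-labda-8(17),13E-dien-19-oate | C=C1[C@@H](CC/C(C)=C/CO[Si](C(C)C)(C(C)C)C(C)C)[C@@]2(C)CCC[C@](C)(C(=O)OC)[C@@H]2C(=O)C1
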